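Count the lifetimes. Before repeating these flasks I wanted one number for each: how many lifetimes of the conversion to target it gets before the end.

| flask | substrate | coupling partner | second reagent | third reagent | capture agent | temperature | remark | time |
|---|---|---|---|---|---|---|---|---|
| midnight | 0.10 M | 1.2 equiv | 1.1 equiv | 1.5 equiv | 2 mM | 85 °C | run made earlier |  |
| spring | 0.10 M | 1.2 equiv | 1.1 equiv | 2.1 equiv | 2 mM | 100 °C | run made earlier |  |
| winter | 0.10 M | 1.2 equiv | 1.1 equiv | 3.3 equiv | 2 mM | 85 °C | run made earlier |  |
| noon | 0.10 M | 0.60 equiv | 1.1 equiv | 1.5 equiv | 2 mM | 100 °C | run made earlier |  |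
| green | 0.10 M | 1.20 equiv (fed, over 30 min) | 1.10 equiv | 1.50 equiv | 2.00 mM |  | the addition at 60 °C, then warmed to 100 °C; the feed brings no volume worth counting | 50 min |
| teal | 0.10 M | 1.20 equiv | 1.10 equiv | 1.50 equiv | 2.00 mM |  | everything together at the start at 60 °C, warmed to 100 °C at 30 min | 50 min |
| grey | 0.10 M | 1.20 equiv (fed, over 8.0 min) | 1.10 equiv | 1.50 equiv | 2.00 mM | 100 °C | all else is in the flask from the start; the feed brings no volume worth counting | 50 min |
| amber | 0.10 M | 1.20 equiv (fed, over 30 min) | 1.10 equiv | 1.50 equiv | 2.00 mM | 100 °C | all else is in the flask from the start; the feed brings no volume worth counting | 50 min |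
| blue | 0.10 M (fed, over 30 min) | 1.20 equiv | 1.10 equiv | 1.50 equiv | 2.00 mM | 100 °C | all else is in the flask from the start; the feed brings no volume worth counting | 50 min |

| run | time / min | target / % |
|---|---|---|
| midnight | 6.00 | 7.4 |
| midnight | 20.0 | 37.8 |
| midnight | 40.0 | 62.1 |
| midnight | 50.0 | 68.1 |
| midnight | 80.0 | 79.7 |
| midnight | 120 | 87.8 |
| spring | 2.00 | 5.7 |
| spring | 6.00 | 29.3 |
| spring | 10.0 | 45.6 |
| spring | 15.0 | 58.2 |
| spring | 25.0 | 71.4 |
| spring | 30.0 | 76.0 |
| winter | 10.0 | 24.3 |
| winter | 20.0 | 45.0 |
| winter | 30.0 | 57.9 |
| winter | 40.0 | 65.6 |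
| winter | 50.0 | 71.9 |
| winter | 60.0 | 76.2 |
| noon | 2.50 | 4.2 |
| noon | 5.00 | 12.1 |
| noon | 8.00 | 20.2 |
| noon | 15.0 | 33.2 |
| noon | 30.0 | 46.2 |

(readings scatter by 0.5 percentage points)

- target is meant together with its crystals
- solid, in amounts per volume of the solution: crystals
- what may be going on: substrate + coupling partner -> intermediate A; second reagent + intermediate A -> intermediate B; third reagent + intermediate B -> target; substrate + second reagent -> side product; intermediate A + capture agent -> trapped intermediate; crystals <-> target

- the flask that comes out highest in amount of target, in percent of the substrate charged, or "all alike" when all lie within 1.5 percentage points (green / teal / grey / amber / blue / all alike)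
- target at the end, in percent of the substrate charged, green
- target at the end, in percent of the substrate charged, teal
- target at the end, in percent of the substrate charged, grey
- target at the end, in percent of the substrate charged, amber
- target at the end, in percent of the substrate charged, blue

How long is a lifetime at 100 °C? Between 10.0 min and 30.0 min the unfinished part of the spring run fell from 54.4 % to 24.0 %. So I read 24.4 min as an averaged lifetime, the time in which the unfinished part falls by the factor e over that stretch. It is an average and not a constant: the spring readings give an apparent rate of 0.0527 /min from 10.0 min to 15.0 min, but a lower 0.0351 /min from 25.0 min to 30.0 min, and the coupling partner, at 1.2 equiv, is not in large excess.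

Does that reading travel, since the spring run had 2.1 equiv of third reagent and these flasks have 1.50 equiv? At 85 °C, going from 1.5 equiv to 3.3 equiv moved the target at 50.0 min by 3.8 percentage points, so I carried the lifetime over and accepted a small error.

What does a feed cost? A charge fed at a steady rate arrives on average at half the feed time. Grey therefore keeps 46.0 min, or 1.88 lifetimes, and amber and blue keep 35.0 min, or 1.43. I reckoned 84.7 % for grey and 76.1 % for amber and blue, a gap of 8.7 points, more than the margin. Green and teal get 20.0 min at 100 °C, or 0.818 lifetimes, fewer than amber. That gives 55.9 %, plus a part from the minutes at 60 °C that I did not reckon.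

The forecast named grey, saying “grey is nearly batch”. It gave grey 83 % (79 % to 86 %), blue 76.5 %, amber 75.5 %, teal 67 % and green 65 %, so its two cold flasks stand above my count of hot minutes.

Grey came highest at 83.3 %, then blue 76.3 %, amber 75.2 %, teal 69.0 % and green 66.4 %. Grey's lead over blue is 7.0 points, more than the margin, and grey still held 11.4 % of its substrate at 50.0 min. The count left 15.3 % unfinished in grey, and the flask left 16.7 %. For amber the two figures are 23.9 % and 24.8 %.

    substrate + coupling partner → intermediate A (k = 0.0140 /M/s, Ea = 53.0 kJ/mol)
    second reagent + intermediate A → intermediate B (k = 0.420 /M/s, Ea = 55.0 kJ/mol)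
    third reagent + intermediate B → target (k = 0.0620 /M/s, Ea = 74.0 kJ/mol)
    substrate + second reagent → side product (k = 3.80 × 10⁻⁴ /M/s, Ea = 65.0 kJ/mol)
    intermediate A + capture agent → trapped intermediate (k = 0.0350 /M/s, Ea = 51.0 kJ/mol)
    crystals ⇌ target, rate k6*(cs6 - [target]) while solid is left; crystals form when [target] > cs6 (solubility = 47.0 mM, k = 0.0400 /s)
    (constants at 100 °C)

A neighbour of grey has 4.80 equiv of coupling partner, 4.00 times the charge. If the lifetime shortens in that proportion, the count becomes 7.53 lifetimes, with nearly all of the charge finished. That neighbour gave 98.5 %.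

The runs are simulated with made-up constants; scatter was added.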